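Numbering used throughout: isoflavan numbering with O1, C2, C3, C4, C4a, C5–C8, C8a for rings C and A, C1'–C6' for ring B, and ring D for the dimethylpyran fused to ring B at C2'–C3'. Compound numbers are those of the steps and the compound list below.

## Analysis of the target

Target 21 is an isoflavan: a chroman (benzene ring A fused to dihydropyran ring C) carrying an aryl group, ring B, on C3, with a 2,2-dimethyl-2H-pyran (ring D) fused to ring B through the C2' oxygen and C3'. Ring A is pentasubstituted and phloroglucinol-derived, with C5–OMe, C7–OH and C8–CHO; the formyl group sits between the C7 hydroxyl and the ring oxygen on C8a. The only stereocenter is C3, of R configuration (checked against the SMILES: C2 > C1' > C4 > H, clockwise). It is a benzylic CH between two methylene groups, with no neighbouring heteroatom or carbonyl to help set it, but for the same reason it cannot epimerise once formed. The sensitive groups are the styrene-type double bond of ring D (which rules out hydrogenolysis, strong Lewis acids and electrophilic oxidants late in the route), the electron-rich salicylaldehyde unit, and two free phenols. The difficulty is to create this isolated benzylic stereocenter enantioselectively while joining two heavily oxygenated, sterically loaded arenes, and to carry aldehyde and chromene through to the end. The strategy rests on the C3–C4 unit: a two-carbon bridge between C1' of ring B (on C3) and C4a of ring A (on C4). This is a vinyl group that has taken up two different aryl groups, and C3 still lacks one carbon (C2), the place where a boron atom can sit and later be exchanged for CH2–O.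

## Retrosynthetic reasoning

**O1–C2 (21 to 20).** Ring C is opened at the aryl ether bond. This leaves C3 untouched and reduces the last step to a 6-exo-tet displacement of a primary sulfonate by the C8a phenoxide. The other phenols of 20 cannot reach C2 through a ring of reasonable size, so no differentiation of the hydroxyls is needed at that stage.

**Protecting groups and leaving group (20 to 19 to 18).** All masks of 20 (three methoxymethyl ethers and the cyclic acetal on the formyl carbon) are chosen to fall in one mild acid treatment. The sulfonate is put on the primary alcohol 18 while every phenol is still protected, so the activation is chemoselective by construction.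

**C2–O and C3–C2 (18 to 17 to 15).** The hydroxymethyl group on C3 is traced back to a CH2–B unit (17), and this to insertion of a one-carbon carbenoid into the C3–B bond of the secondary benzylic boronate 15 by way of the ate complex 16. Cutting here makes boron on C3 the single handle that both results from the key step and delivers C2. The 1,2-shift is stereoretentive at C3, so the configuration set in 15 is carried into 21 unchanged. The homologation needs a formyl carbon that tolerates organolithium reagents, which is why ring A carries it as an acetal.

**C3–C1' and C4–C4a (15 to 5, 12 and 13).** Both aryl–carbon bonds of the bridge are cut at once. This returns the two arenes as fully substituted blocks (aryllithium 13 carrying rings B and D, bromide 5 carrying ring A) and the bridge as the two-carbon boronate 12. Cutting elsewhere, for instance at C2–C3 or inside an arene, would leave the stereocenter to be made by a separate operation. In the forward sense 13 and 12 form the ate complex 14, and a chiral palladium catalyst must then make ring B migrate from boron to C3 while ring A is delivered to C4, with control of the C3 configuration.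

**Rings B and D (13 to 11 to 9 to 7 and 8 to 6).** Aryllithium 13 comes from bromide 11 by halogen–lithium exchange. Ring D of 11 is opened by a retro-Claisen/electrocyclisation sequence (through 10) to the aryl propargyl ether 9, made from phenol 7 and the propargylic chloride 8. The bromine of 6 has two roles: it blocks one ortho position, so the rearrangement can only go to the carbon between the two oxygens, and it becomes the lithium of 13. The task in the forward direction is to tell the two hydroxyls of 6 apart.

**Ring A block (5 to 4 to 3 to 2 to 1).** The acetal of 5 is traced to aldehyde 4, the bromine to an electrophilic substitution on 3, the two acetal-type ethers to diol 2, and the methyl ether to the most acidic hydroxyl of 1. Compounds 2 and 3 are mirror-symmetric, so the two open ring positions are equivalent and bromination has no regiochemical choice. The acetal has to be formed without protic acid, because the aryl methoxymethyl ethers of 4 would not survive the usual acid-catalysed exchange with a diol.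

## Alternatives that were turned down

**Alternative 1: ring B assembled on the chroman by a vinylketene benzannulation.**
- Disconnection: four bonds of ring B (C1'–C2', C2'–C3', C4'–C5', C5'–C6') are cut. This leads back to the chroman-3-yl diazo enone A2 and the prenyl-substituted siloxyalkyne A3.
- Forward key step: visible-light Wolff rearrangement of A2 gives a vinylketene, which adds A3 and electrocyclises to the 2'-hydroxy-3'-prenyl-4'-silyloxyaryl isoflavan A1.
- For it: the substitution pattern of ring B is fixed by the mechanism, the free 2'-hydroxyl and the adjacent prenyl group are placed exactly for a later oxidative closure of ring D, and no hindered cross-coupling is needed. On regiochemical certainty of ring B it is at least as good as the chosen route, which depends on telling apart the two hydroxyls of 6.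
- Against it: the key step creates no stereocenter. C3 must be set earlier, and in A2 it is γ to the enone carbonyl, so vinylogous enolisation during the preparation of the diazo ketone can erode it. Ring B is built atom by atom, and after A1 the route still needs chromene formation, desilylation and reduction of the dioxinone to the aldehyde.
- Comparison: the chosen route buys rings B and D as one block (11, three steps) and spends its key step on the stereocenter and two skeletal bonds at once.

**Alternative 2: a pterocarpan as a temporary ring that relays the C3 configuration.**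
- Disconnection: the target is derived from the cis-pterocarpan A4 by reductive cleavage of the benzylic C4–O bond, and A4 from the 2'-hydroxyisoflav-3-ene A5.
- Forward key step: a confined chiral Brønsted acid protonates C3 of A5 and the 2'-hydroxyl captures the C4 benzylic cation.
- For it: A5 comes from classical isoflavone chemistry with no sterically demanding metal-catalysed coupling, and the stereocenter is set by proton transfer with an organic catalyst. On robustness of fragment assembly it is stronger than the chosen route.
- Against it: the C4 cation is reversibly accessible under the same acid, and loss of the C3 proton returns A5, so the C3 configuration can leak away. Ring D is not yet present in A4 and has to be annulated onto ring B by a high-temperature rearrangement after the stereocenter is made, followed by desilylation and adjustment of the dioxinone to the aldehyde. The temporary C4–O bond costs one step to make and one to break.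
- Comparison: the chosen route has no temporary ring, carries ring D from the start, and never places C3 next to a cationic or carbonyl carbon.

**Alternative 3: aminocatalytic ortho-quinone methide annulation closing ring C.**
- Disconnection: C3–C4 and O1–C2 are cut. This gives the ring A ortho-quinone methide A8 (released by base from a stable precursor) and the ring B arylacetaldehyde A7.
- Forward key step: the chiral enamine of A7 adds to the methylene of A8 and the phenoxide closes onto the iminium carbon to give lactol A6.
- For it: this is the most convergent plan. One step forms two bonds, ring C and the stereocenter from two complete fragments, and it avoids oxidative addition at a di-ortho-substituted aryl bromide. On convergence and step count around ring C it is stronger than the chosen route.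
- Against it: in A6 the stereocenter is α to a masked aldehyde, and ring–chain tautomerism exposes an α-aryl aldehyde that enolises easily. The lactol must then be deoxygenated with a silane and acid, conditions that threaten the ring D double bond. A7 itself is a self-condensing arylacetaldehyde with an ortho substituent that slows enamine formation.
- Comparison: the chosen route needs five steps after its key step instead of two or three, but C3 is configurationally inert in every intermediate and no reductive acid step meets the chromene.

Key step: step 8

Remark on the chemistry: the antipode of the ferrocenyl bisphosphine in step 8 is taken to be the one that delivers the R-configured boronate 15. Both antipodes of this ligand family are available, so the sense of induction is a matter of ligand choice.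

## Route

Step 1
Reactants: 1 2,4,6-trihydroxybenzaldehyde
Product: 2 2,6-dihydroxy-4-methoxybenzaldehyde
Conditions: MeI (1.05 equiv), K2CO3 (1.0 equiv), acetone, rt
Reagents that add atoms: iodomethane, CI
Why: Regioselective Williamson etherification: the 4-hydroxyl is para to the formyl group, the most acidic and the only one not held in a hydrogen bond to the carbonyl, so with one equivalent of base it should be alkylated first.

Step 2
Reactants: 2 2,6-dihydroxy-4-methoxybenzaldehyde
Product: 3 4-methoxy-2,6-bis(methoxymethoxy)benzaldehyde
Conditions: NaH (2.4 equiv), MOMCl (2.4 equiv), DMF, 0 °C → rt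
Reagents that add atoms: chloromethyl methyl ether, COCCl
Why: O-alkylation of the phenoxides with a reactive α-chloro ether; full deprotonation with NaH overcomes the hydrogen bonding of the hydroxyls to the carbonyl, and the aldehyde has no enolisable position.

Step 3
Reactants: 3 4-methoxy-2,6-bis(methoxymethoxy)benzaldehyde
Product: 4 3-bromo-4-methoxy-2,6-bis(methoxymethoxy)benzaldehyde
Conditions: NBS (1.0 equiv), MeCN, 0 °C → rt
Reagents that add atoms: N-bromosuccinimide, O=C1CCC(=O)N1Br
Why: Electrophilic aromatic bromination; the two open positions are equivalent by symmetry and each is ortho or para to three oxygens, the formyl group and the first bromine should hold the reaction at one substitution, and the neutral conditions spare the acetal-type ethers.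

Step 4
Reactants: 4 3-bromo-4-methoxy-2,6-bis(methoxymethoxy)benzaldehyde
Product: 5 2-[3-bromo-4-methoxy-2,6-bis(methoxymethoxy)phenyl]-1,3-dioxolane
Conditions: Me3SiOCH2CH2OSiMe3 (1.5 equiv), Me3SiOTf (5 mol%), CH2Cl2, −78 → −30 °C; pyridine quench
Reagents that add atoms: 1,2-bis(trimethylsilyloxy)ethane, C[Si](C)(C)OCCO[Si](C)(C)C
Why: Noyori acetalisation: the silyl triflate activates the carbonyl oxygen (the most basic site of this vinylogous carbonate), the resulting trioxygenated benzylic oxocarbenium ion is strongly stabilised, and hexamethyldisiloxane formation drives the exchange. The medium is aprotic and cold with only catalytic silyl triflate, conditions under which aryl methoxymethyl ethers are normally retained, whereas Brønsted acid with a free diol would cleave them.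

Step 5
Reactants: 6 4-bromoresorcinol
Product: 7 2-bromo-5-(methoxymethoxy)phenol
Conditions: MOMCl (1.0 equiv), i-Pr2NEt (1.1 equiv), CH2Cl2, −20 → 0 °C
Reagents that add atoms: chloromethyl methyl ether, COCCl
Why: Selective mono-etherification: the hydroxyl para to bromine is sterically open and the more nucleophilic one, whereas the hydroxyl ortho to bromine is shielded, inductively deactivated and engaged in an O–H···Br contact; with a hindered amine base and one equivalent of reagent the open hydroxyl should react preferentially, and the isomer and the bis-ether are removed by chromatography.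

Step 6
Reactants: 7 2-bromo-5-(methoxymethoxy)phenol; 8 3-chloro-3-methylbut-1-yne
Product: 9 1-bromo-4-(methoxymethoxy)-2-[(2-methylbut-3-yn-2-yl)oxy]benzene
Conditions: CuCl2·2H2O (1 mol%), DBU (1.3 equiv), MeCN, 0 °C
Reagents that add atoms: none
Why: Copper-catalysed propargylic etherification of a phenol with a tertiary propargylic chloride (through a copper acetylide/allenylidene species); this avoids the elimination that plagues uncatalysed substitution at a tertiary centre and tolerates the ortho bromine.

Step 7
Reactants: 9 1-bromo-4-(methoxymethoxy)-2-[(2-methylbut-3-yn-2-yl)oxy]benzene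
Product: 11 8-bromo-5-(methoxymethoxy)-2,2-dimethyl-2H-chromene, via allenylphenol 10 (not isolated)
Conditions: o-xylene, 140 °C (sealed tube)
Reagents that add atoms: none
Why: Aromatic propargyl Claisen rearrangement to the only free ortho carbon (the other bears bromine), enolisation to 10, then 1,5-hydrogen shift and oxa-6π-electrocyclisation close ring D; the gem-dimethyl group accelerates the sigmatropic step and the conditions are neutral.

Step 8
Reactants: 11 8-bromo-5-(methoxymethoxy)-2,2-dimethyl-2H-chromene; 12 vinylboronic acid pinacol ester; 5 2-[3-bromo-4-methoxy-2,6-bis(methoxymethoxy)phenyl]-1,3-dioxolane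
Product: 15 2-[(1R)-2-[3-(1,3-dioxolan-2-yl)-6-methoxy-2,4-bis(methoxymethoxy)phenyl]-1-[5-(methoxymethoxy)-2,2-dimethyl-2H-chromen-8-yl]ethyl]-4,4,5,5-tetramethyl-1,3,2-dioxaborolane, via aryllithium 13 (not isolated), via vinylboron ate complex 14 (not isolated)
Conditions: 11, t-BuLi (2.0 equiv), Et2O, −78 °C; 12, −78 °C → rt; solvent exchange to THF; 5, Pd(OAc)2 (3 mol%), 1,1'-bis[bis(4-methoxy-3,5-dimethylphenyl)phosphino]-2,2'-bis[α-(dimethylamino)benzyl]ferrocene (single antipode, 3.6 mol%), NaOTf (2.5 equiv), THF, 60 °C
Reagents that add atoms: none
Why: Bromine–lithium exchange on 11 (faster at −78 °C than ether-directed ortho-lithiation) gives 13, which adds to the empty boron orbital of 12 to give the four-coordinate ate complex 14. Zerovalent palladium, formed from Pd(OAc)2 and the chiral ferrocenyl bisphosphine, inserts into the C–Br bond of 5, and NaOTf removes bromide as NaBr so that the cationic divalent palladium aryl can bind the vinyl group of 14 as a π-acid. This binding triggers a 1,2-metalate shift in which the ring B aryl group moves from boron to C3, anti to palladium, while palladium bonds to the terminal carbon C4; reductive elimination then forms C4–C4a and returns zerovalent palladium. The closest known reaction type is the palladium-catalysed enantioselective conjunctive cross-coupling of vinylboron ate complexes with aryl triflates and, with triflate salt additives, aryl bromides. No ring is closed in this step. The C3 stereocenter is set in the migration step by enantiofacial binding of the vinyl group in the chiral pocket of the bisphosphine palladium aryl complex, and the ligand antipode is chosen for R. Regiochemistry is inherent in the mechanism (migrating group to the boron-bearing carbon, electrophile to the terminal carbon); what must be won is metalate shift over direct Suzuki-type transfer of aryl or vinyl, which the wide-bite-angle ligand and halide removal favour, and the OMe and OCH2OMe groups beside the C–Br bond are the smallest ortho substituents the target allows. The ring D double bond is not part of an ate complex and is a poor ligand for the hindered palladium aryl, so it should remain untouched.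

Step 9
Reactants: 15 2-[(1R)-2-[3-(1,3-dioxolan-2-yl)-6-methoxy-2,4-bis(methoxymethoxy)phenyl]-1-[5-(methoxymethoxy)-2,2-dimethyl-2H-chromen-8-yl]ethyl]-4,4,5,5-tetramethyl-1,3,2-dioxaborolane
Product: 17 2-[(2R)-3-[3-(1,3-dioxolan-2-yl)-6-methoxy-2,4-bis(methoxymethoxy)phenyl]-2-[5-(methoxymethoxy)-2,2-dimethyl-2H-chromen-8-yl]propyl]-4,4,5,5-tetramethyl-1,3,2-dioxaborolane, via chloromethyl boron ate complex 16 (not isolated)
Conditions: BrCH2Cl (2.0 equiv), n-BuLi (1.8 equiv, added last), THF, −78 °C → rt
Reagents that add atoms: bromochloromethane, ClCBr
Why: Matteson homologation: chloromethyllithium, generated in the presence of the boronate by fast bromine–lithium exchange, adds to boron to give 16, and C3 then migrates from boron to the CH2 carbon with loss of chloride and retention of configuration at C3. The acetal keeps the formyl carbon away from the organolithium reagents.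

Step 10
Reactants: 17 2-[(2R)-3-[3-(1,3-dioxolan-2-yl)-6-methoxy-2,4-bis(methoxymethoxy)phenyl]-2-[5-(methoxymethoxy)-2,2-dimethyl-2H-chromen-8-yl]propyl]-4,4,5,5-tetramethyl-1,3,2-dioxaborolane
Product: 18 (2R)-3-[3-(1,3-dioxolan-2-yl)-6-methoxy-2,4-bis(methoxymethoxy)phenyl]-2-[5-(methoxymethoxy)-2,2-dimethyl-2H-chromen-8-yl]propan-1-ol
Conditions: NaBO3·4H2O (4 equiv), THF/H2O (1:1), rt
Reagents that add atoms: sodium perborate tetrahydrate, [Na+].[O-]OB=O.O.O.O.O
Why: Oxidation of a primary alkyl boronate by peroxide addition to boron and 1,2-shift of carbon to oxygen; perborate is nearly neutral, so the acetal, the ethers and the electron-rich ring D alkene (inert to nucleophilic peroxide) are not at risk, and C3 is not involved.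

Step 11
Reactants: 18 (2R)-3-[3-(1,3-dioxolan-2-yl)-6-methoxy-2,4-bis(methoxymethoxy)phenyl]-2-[5-(methoxymethoxy)-2,2-dimethyl-2H-chromen-8-yl]propan-1-ol
Product: 19 (2R)-3-[3-(1,3-dioxolan-2-yl)-6-methoxy-2,4-bis(methoxymethoxy)phenyl]-2-[5-(methoxymethoxy)-2,2-dimethyl-2H-chromen-8-yl]propyl methanesulfonate
Conditions: MsCl (1.3 equiv), Et3N (2 equiv), CH2Cl2, 0 °C
Reagents that add atoms: methanesulfonyl chloride, CS(=O)(=O)Cl
Why: Sulfonylation of the only free hydroxyl (through the sulfene); all phenols are still protected and the basic medium preserves the acetal.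

Step 12
Reactants: 19 (2R)-3-[3-(1,3-dioxolan-2-yl)-6-methoxy-2,4-bis(methoxymethoxy)phenyl]-2-[5-(methoxymethoxy)-2,2-dimethyl-2H-chromen-8-yl]propyl methanesulfonate
Product: 20 (2R)-3-(3-formyl-2,4-dihydroxy-6-methoxyphenyl)-2-(5-hydroxy-2,2-dimethyl-2H-chromen-8-yl)propyl methanesulfonate
Conditions: 2 M aq. HCl, MeOH/THF, rt → 35 °C
Reagents that add atoms: water, O
Why: Acid-catalysed cleavage of the three methoxymethyl ethers (transfer of the CH2OMe unit to methanol) and hydrolysis of the very labile trioxygenated aryl acetal in one operation. A β-branched primary mesylate solvolyses slowly under these conditions, and a 2,2-dimethylchromene normally tolerates dilute acid at this temperature.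

Step 13
Reactants: 20 (2R)-3-(3-formyl-2,4-dihydroxy-6-methoxyphenyl)-2-(5-hydroxy-2,2-dimethyl-2H-chromen-8-yl)propyl methanesulfonate
Product: 21 (3R)-7-hydroxy-3-(5-hydroxy-2,2-dimethyl-2H-chromen-8-yl)-5-methoxy-3,4-dihydro-2H-chromene-8-carbaldehyde
Conditions: K2CO3 (1.1 equiv), DMF (0.01 M), rt
Reagents that add atoms: none
Why: Intramolecular Williamson etherification, 6-exo-tet: with about one equivalent of weak base only the acidic salicylaldehyde-type phenols of ring A are ionised, and of all the phenoxides only the one on C8a can reach C2 through a six-membered transition state, which closes ring C. C3 is not involved and keeps its R configuration.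

## Compound list

1 | 2,4,6-trihydroxybenzaldehyde | O=Cc1c(O)cc(O)cc1O | starting material
2 | 2,6-dihydroxy-4-methoxybenzaldehyde | COc1cc(O)c(C=O)c(O)c1 | intermediate
3 | 4-methoxy-2,6-bis(methoxymethoxy)benzaldehyde | COCOc1cc(OC)cc(OCOC)c1C=O | intermediate
4 | 3-bromo-4-methoxy-2,6-bis(methoxymethoxy)benzaldehyde | COc1cc(OCOC)c(C=O)c(OCOC)c1Br | intermediate
5 | 2-[3-bromo-4-methoxy-2,6-bis(methoxymethoxy)phenyl]-1,3-dioxolane | COc1cc(OCOC)c(C2OCCO2)c(OCOC)c1Br | intermediate
6 | 4-bromoresorcinol (4-bromobenzene-1,3-diol) | Oc1ccc(Br)c(O)c1 | starting material
7 | 2-bromo-5-(methoxymethoxy)phenol | COCOc1ccc(Br)c(O)c1 | intermediate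
8 | 3-chloro-3-methylbut-1-yne | CC(C)(Cl)C#C | starting material
9 | 1-bromo-4-(methoxymethoxy)-2-[(2-methylbut-3-yn-2-yl)oxy]benzene | COCOc1ccc(Br)c(OC(C)(C)C#C)c1 | intermediate
10 | 6-bromo-3-(methoxymethoxy)-2-(3-methylbuta-1,2-dien-1-yl)phenol | COCOc1ccc(Br)c(O)c1C=C=C(C)C | intermediate (not isolated)
11 | 8-bromo-5-(methoxymethoxy)-2,2-dimethyl-2H-chromene | COCOc1ccc(Br)c2OC(C)(C)C=Cc12 | intermediate
12 | vinylboronic acid pinacol ester | C=CB1OC(C)(C)C(C)(C)O1 | starting material
13 | [5-(methoxymethoxy)-2,2-dimethyl-2H-chromen-8-yl]lithium | [Li]c1ccc(OCOC)c2c1OC(C)(C)C=C2 | intermediate (not isolated)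
14 | lithium [5-(methoxymethoxy)-2,2-dimethyl-2H-chromen-8-yl](vinyl)(pinacolato)borate | [Li+].C=C[B-]1(c2ccc(OCOC)c3c2OC(C)(C)C=C3)OC(C)(C)C(C)(C)O1 | intermediate (not isolated)
15 | 2-[(1R)-2-[3-(1,3-dioxolan-2-yl)-6-methoxy-2,4-bis(methoxymethoxy)phenyl]-1-[5-(methoxymethoxy)-2,2-dimethyl-2H-chromen-8-yl]ethyl]-4,4,5,5-tetramethyl-1,3,2-dioxaborolane | COc1cc(OCOC)c(C2OCCO2)c(OCOC)c1C[C@H](c1ccc(OCOC)c2c1OC(C)(C)C=C2)B1OC(C)(C)C(C)(C)O1 | intermediate
16 | lithium (chloromethyl)[(1R)-2-[3-(1,3-dioxolan-2-yl)-6-methoxy-2,4-bis(methoxymethoxy)phenyl]-1-[5-(methoxymethoxy)-2,2-dimethyl-2H-chromen-8-yl]ethyl](pinacolato)borate | COc1cc(OCOC)c(C2OCCO2)c(OCOC)c1C[C@H](c1ccc(OCOC)c2c1OC(C)(C)C=C2)[B-]1(CCl)OC(C)(C)C(C)(C)O1.[Li+] | intermediate (not isolated)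
17 | 2-[(2R)-3-[3-(1,3-dioxolan-2-yl)-6-methoxy-2,4-bis(methoxymethoxy)phenyl]-2-[5-(methoxymethoxy)-2,2-dimethyl-2H-chromen-8-yl]propyl]-4,4,5,5-tetramethyl-1,3,2-dioxaborolane | COc1cc(OCOC)c(C2OCCO2)c(OCOC)c1C[C@H](c1ccc(OCOC)c2c1OC(C)(C)C=C2)CB1OC(C)(C)C(C)(C)O1 | intermediate
18 | (2R)-3-[3-(1,3-dioxolan-2-yl)-6-methoxy-2,4-bis(methoxymethoxy)phenyl]-2-[5-(methoxymethoxy)-2,2-dimethyl-2H-chromen-8-yl]propan-1-ol | COc1cc(OCOC)c(C2OCCO2)c(OCOC)c1C[C@H](c1ccc(OCOC)c2c1OC(C)(C)C=C2)CO | intermediate
19 | (2R)-3-[3-(1,3-dioxolan-2-yl)-6-methoxy-2,4-bis(methoxymethoxy)phenyl]-2-[5-(methoxymethoxy)-2,2-dimethyl-2H-chromen-8-yl]propyl methanesulfonate | COc1cc(OCOC)c(C2OCCO2)c(OCOC)c1C[C@H](c1ccc(OCOC)c2c1OC(C)(C)C=C2)COS(C)(=O)=O | intermediate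
20 | (2R)-3-(3-formyl-2,4-dihydroxy-6-methoxyphenyl)-2-(5-hydroxy-2,2-dimethyl-2H-chromen-8-yl)propyl methanesulfonate | COc1cc(O)c(C=O)c(O)c1C[C@H](c1ccc(O)c2c1OC(C)(C)C=C2)COS(C)(=O)=O | intermediate
21 | (3R)-7-hydroxy-3-(5-hydroxy-2,2-dimethyl-2H-chromen-8-yl)-5-methoxy-3,4-dihydro-2H-chromene-8-carbaldehyde | COc1cc(O)c(C=O)c2c1C[C@H](c1ccc(O)c3c1OC(C)(C)C=C3)CO2 | target

## Step count and least certain steps

Total: 13 steps. Longest linear sequence: 10 steps (steps 1–4, then 8–13); the ring B branch (steps 5–7) joins at step 8.

**Step 8 (key step).**
- What may go wrong: oxidative addition into the electron-rich C–Br bond flanked by two ortho oxygens may be slow. The ate complex 14 would then decay by protodeboronation or transfer its aryl or vinyl group directly to palladium. Chelation of the ortho acetal-type ether to palladium, or residual bromide, may block vinyl binding. A di-ortho-substituted aryl on palladium may also weaken facial discrimination.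
- Fallback (sets out from 11, 12 and 5, comes back at 15): the C–B bonds and the stereocenter are made first, and the aryl–alkyl bond afterwards by ordinary transmetalation.
  - Suzuki–Miyaura vinylation of 11 with 12 (Pd(PPh3)4, K2CO3, dioxane/H2O, 90 °C) gives 5-(methoxymethoxy)-2,2-dimethyl-8-vinyl-2H-chromene F1.
  - Platinum-catalysed enantioselective diboration of the terminal alkene (bis(pinacolato)diboron, Pt(dba)3, i.e. tris(dibenzylideneacetone)platinum, with a TADDOL-derived phosphonite of the appropriate antipode, THF, 60 °C) gives 2,2'-[(1R)-1-[5-(methoxymethoxy)-2,2-dimethyl-2H-chromen-8-yl]ethane-1,2-diyl]bis(4,4,5,5-tetramethyl-1,3,2-dioxaborolane) F2. This diboration is selective for monosubstituted alkenes, so the internal ring D alkene should be left alone.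
  - Site-selective Suzuki–Miyaura coupling of the primary C–B bond of F2 with 5 (Pd(OAc)2, 2-dicyclohexylphosphino-2',6'-diisopropoxybiphenyl, KOH, THF/H2O, 70 °C) gives 15. This ligand is designed for di-ortho-substituted aryl halides.

**Step 4.**
- What may go wrong: loss of methoxymethyl groups by silyl-triflate-promoted exchange, or incomplete conversion of the deactivated, doubly ortho-substituted aldehyde.
- Fallback (sets out from 2, comes back at 5): the acetal is made with ordinary Brønsted acid while the phenols carry acid-stable allyl groups, and these are exchanged afterwards.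
  - NBS (1.0 equiv, THF, −78 → 0 °C) gives 3-bromo-2,6-dihydroxy-4-methoxybenzaldehyde F3.
  - Allyl bromide and K2CO3 in DMF give 2,6-bis(allyloxy)-3-bromo-4-methoxybenzaldehyde F4.
  - Ethylene glycol and catalytic TsOH in benzene with water removal give 2-[2,6-bis(allyloxy)-3-bromo-4-methoxyphenyl]-1,3-dioxolane F5.
  - Pd(PPh3)4 (catalytic) with morpholine in THF at rt removes both allyl groups under basic conditions to give 4-bromo-2-(1,3-dioxolan-2-yl)-5-methoxybenzene-1,3-diol F6. Oxidative addition of zerovalent palladium to the hindered, electron-rich C–Br bond is not expected at this temperature.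
  - F6 is taken without chromatography into NaH and MOMCl in DMF to give 5.

**Step 12 (with its consequence for step 13).**
- What may go wrong: solvolysis or aryl-assisted ionisation of the primary sulfonate by the electron-rich ring B during acid treatment, and addition of methanol or HCl across the ring D double bond. In step 13, participation of a ring B phenoxide in displacing the sulfonate could scramble the chain if too much base is used.
- Fallback (sets out from 18, comes back at 21): the leaving group is avoided altogether.
  - Alcohol 18 is unmasked with the same dilute acid, which can now be run colder and longer because no leaving group is present, to give 2,6-dihydroxy-3-[(2R)-3-hydroxy-2-(5-hydroxy-2,2-dimethyl-2H-chromen-8-yl)propyl]-4-methoxybenzaldehyde F7.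
  - Ring C is closed under neutral Mitsunobu conditions (PPh3, diisopropyl azodicarboxylate, THF, 0 °C, high dilution). The acidic formyl-flanked phenol on C8a is the best pronucleophile and the only one that can form a six-membered ring, which gives 21.

**Step 5.**
- What may go wrong: insufficient discrimination between the two hydroxyls of 6 and double etherification, since the alkylating agent is small.
- Fallback (sets out from 6, comes back at 11): the selectivity is put on a purely steric footing.
  - i-Pr3SiCl and imidazole in CH2Cl2 silylate the unhindered hydroxyl to give 2-bromo-5-[(triisopropylsilyl)oxy]phenol F8.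
  - Copper-catalysed etherification with 8 as in step 6 gives [4-bromo-3-[(2-methylbut-3-yn-2-yl)oxy]phenoxy]triisopropylsilane F9.
  - Heating as in step 7 gives [(8-bromo-2,2-dimethyl-2H-chromen-5-yl)oxy]triisopropylsilane F10.
  - Bu4NF in THF gives 8-bromo-2,2-dimethyl-2H-chromen-5-ol F11.
  - MOMCl and i-Pr2NEt give 11.

## Further compounds

F1 | step 8 | 5-(methoxymethoxy)-2,2-dimethyl-8-vinyl-2H-chromene | C=Cc1ccc(OCOC)c2c1OC(C)(C)C=C2
F2 | step 8 | 2,2'-[(1R)-1-[5-(methoxymethoxy)-2,2-dimethyl-2H-chromen-8-yl]ethane-1,2-diyl]bis(4,4,5,5-tetramethyl-1,3,2-dioxaborolane) | CC1(C)OB(C[C@H](c2ccc(OCOC)c3c2OC(C)(C)C=C3)B2OC(C)(C)C(C)(C)O2)OC1(C)C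
F3 | step 4 | 3-bromo-2,6-dihydroxy-4-methoxybenzaldehyde | COc1cc(O)c(C=O)c(O)c1Br
F4 | step 4 | 2,6-bis(allyloxy)-3-bromo-4-methoxybenzaldehyde | COc1cc(OCC=C)c(C=O)c(OCC=C)c1Br
F5 | step 4 | 2-[2,6-bis(allyloxy)-3-bromo-4-methoxyphenyl]-1,3-dioxolane | COc1cc(OCC=C)c(C2OCCO2)c(OCC=C)c1Br
F6 | step 4 | 4-bromo-2-(1,3-dioxolan-2-yl)-5-methoxybenzene-1,3-diol | COc1cc(O)c(C2OCCO2)c(O)c1Br
F7 | step 12 | 2,6-dihydroxy-3-[(2R)-3-hydroxy-2-(5-hydroxy-2,2-dimethyl-2H-chromen-8-yl)propyl]-4-methoxybenzaldehyde | COc1cc(O)c(C=O)c(O)c1C[C@H](c1ccc(O)c2c1OC(C)(C)C=C2)CO
F8 | step 5 | 2-bromo-5-[(triisopropylsilyl)oxy]phenol | CC(C)[Si](Oc1ccc(Br)c(O)c1)(C(C)C)C(C)C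
F9 | step 5 | [4-bromo-3-[(2-methylbut-3-yn-2-yl)oxy]phenoxy]triisopropylsilane | CC(C)[Si](Oc1ccc(Br)c(OC(C)(C)C#C)c1)(C(C)C)C(C)C
F10 | step 5 | [(8-bromo-2,2-dimethyl-2H-chromen-5-yl)oxy]triisopropylsilane | CC(C)[Si](Oc1ccc(Br)c2OC(C)(C)C=Cc12)(C(C)C)C(C)C
F11 | step 5 | 8-bromo-2,2-dimethyl-2H-chromen-5-ol | Oc1ccc(Br)c2OC(C)(C)C=Cc12
A1 | alternative 1 | (3R)-isoflavan with ring B as 2'-hydroxy-3'-prenyl-4'-(triisopropylsilyloxy)phenyl and ring A as dioxinone | COc1cc2OC(C)(C)OC(=O)c2c2c1C[C@H](c1ccc(O[Si](C(C)C)(C(C)C)C(C)C)c(CC=C(C)C)c1O)CO2
A2 | alternative 1 | chroman-3-yl diazo enone (ring A as dioxinone, (E)-4-diazo-3-oxobut-1-enyl group on C3) | COc1cc2OC(C)(C)OC(=O)c2c2c1C[C@H](/C=C/C(=O)C=[N+]=[N-])CO2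
A3 | alternative 1 | triisopropyl[(5-methylhex-4-en-1-yn-1-yl)oxy]silane | CC(C)=CCC#CO[Si](C(C)C)(C(C)C)C(C)C
A4 | alternative 2 | cis-pterocarpan with ring A as dioxinone and a triisopropylsilyl ether on the future 4'-oxygen | COc1cc2OC(C)(C)OC(=O)c2c2c1[C@@H]1Oc3cc(O[Si](C(C)C)(C(C)C)C(C)C)ccc3[C@@H]1CO2
A5 | alternative 2 | 2'-hydroxy-4'-(triisopropylsilyloxy)isoflav-3-ene with ring A as dioxinone | COc1cc2OC(C)(C)OC(=O)c2c2c1C=C(c1ccc(O[Si](C(C)C)(C(C)C)C(C)C)cc1O)CO2
A6 | alternative 3 | (3R)-3-aryl-chroman-2-ol (anomeric mixture at C2), ring A as dioxinone, tert-butyldimethylsilyl ether on ring B | COc1cc2OC(C)(C)OC(=O)c2c2c1C[C@H](c1ccc(O[Si](C)(C)C(C)(C)C)c3c1OC(C)(C)C=C3)C(O)O2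
A7 | alternative 3 | 2-[5-(tert-butyldimethylsilyloxy)-2,2-dimethyl-2H-chromen-8-yl]acetaldehyde | O=CCc1ccc(O[Si](C)(C)C(C)(C)C)c2c1OC(C)(C)C=C2
A8 | alternative 3 | ring A ortho-quinone methide (dioxinone-fused 6-methylidenecyclohexa-2,4-dienone with 5-methoxy group) | COC1=CC2=C(C(=O)OC(C)(C)O2)C(=O)C1=C
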